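# Proposal: synthesis of CNP0316493.2 through a two-fold Wittig–Still rearrangement

## The problem

The target is built from five phenylpropanoid units. Its centre is a cis-fused 3,7-dioxabicyclo[3.3.0]octane (furofuran) with exo 4-oxy-3,5-dimethoxyphenyl groups at C7 and C7'; phenol oxygen O-4' carries a guaiacylglycerol unit (G1) through an 8-O-4 ether, O-4 carries a second (G2), and the phenol oxygen of G2 carries a third (G3). There are ten stereocentres: four in the core (7R,8S,7'R,8'S) and two in each side unit, all erythro, with G1 and G2 as 7S,8R and G3 as 7R,8S. In the core, the ring-fusion centres C8 and C8' can control C7 and C7', because an aryl group prefers the exo face of the bicycle. The side units are separated from the core and from each other by flat aryl ether spacers, so each needs its own reagent control, and G3 needs the opposite sense to G1 and G2. The core is C2-symmetric but its two ends carry different chains, so the two phenols have to be told apart once. Every benzylic C–O bond (two ring ethers, three secondary alcohols) is para to an oxygen and is therefore open to acid ionisation and to hydrogenolysis; the free phenols are easily oxidised, and C8 of a side unit is base-labile while it is α to a carbonyl. The feature that opens the core is that C8 and C8' are bonded to each other and each carries one CH2–O carbon (C9, C9') and one benzylic carbon (C7, C7'). If C7 and C7' are read as aldehydes masked as propenyl groups, each C8–C9 bond is the new bond of a homoallylic alcohol, the retron of a [2,3]-Wittig shift, and the two retrons share the C8–C8' bond, which maps onto the central single bond of a C2-symmetric (Z,Z)-diene.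

## Retrosynthesis

**Side units (three times the same pair of cuts).** Each guaiacylglycerol unit is cut at C7–C8 (aldol) and at the aryl O–C8 bond (Williamson), with C9 as the carbonyl of an N-acyloxazolidinone. The neighbouring cut, displacement at a secondary C8 of a finished C7–C9 fragment by a 2,6-dimethoxyphenoxide, would be slow and prone to elimination. The chosen cut makes the ether at a primary carbon and lets one auxiliary set C8 and C7 together.

- G3: target 39 comes from silyl ether 38, adduct 37 and imide 34, that is from phenol 31, bromoacetyl imide 33 and vanillin acetate 27.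
- G2: 31 comes from adduct 30 and imide 26, that is from phenol 25, bromoacetyl imide 18 and 27.
- G1: 25 comes from 24, 23 and 19, that is from the mono-benzyl ether 16, 18 and silyl-protected vanillin 21.

Each removal takes away two stereocentres and about a fifth of the mass. The forward reaction must be an anti-selective aldol with the face fixed by the auxiliary ((R) for G1 and G2, (S) for G3), and only one phenol may be free at a time. The acetate of 27 is lost in the reductive removal of the auxiliary, the benzyl group holds O-4 and the triisopropylsilyl group holds the G1 phenol.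

**Telling the ends apart.** 16 is the mono-benzyl ether of diphenol 15. The two phenols are homotopic, so there is only one mono-ether. The statistical step is placed here because 15 is the cheapest compound on which it can be done and unreacted 15 can be recovered and used again.

**Ring ethers of the core.** Cutting C7–O and C7'–O of 15 (through bis-silyl ether 14) gives tetraol 13. This is preferred over cutting the C8–C8' bond (oxidative dimerisation, which is racemic) because C8 and C8' then come from an earlier, enantiocontrolled step. The closure must place both aryl groups exo.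

**Aryl–C7 bonds.** 13 is cut into bis-lactol 9 and two molecules of arylmagnesium bromide 12 (from bromide 11, from phenol 10). The precursor 9 has six carbons and two stereocentres. The addition only has to be faster than enolisation of the open aldehyde.

**C7 and C7' carbonyls.** 9 is the ozonolysis product of diene-diol 8; the propenyl groups are the masked aldehydes. Nothing else in 8 is oxidisable.

**C8–C9 and C8'–C9' (key cut).** 8 is the product of a two-fold [2,3]-shift of the bis(stannylmethyl) ether 5. Against an enolate alkylation or conjugate addition, this cut sets both tertiary centres by 1,3-chirality transfer from two cheap carbinol centres and needs no auxiliary. The forward reaction must proceed twice with full transfer and without a [1,2]-shift.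

**The diene.** 5 comes from diol 3 and two molecules of tributyl(iodomethyl)stannane 4, one for each hydroxyl. 3 is the semi-reduction product of diyne 2, and 2 is the oxidative dimer of two molecules of (R)-but-3-yn-2-ol 1. All carbons of the core except the aryl groups thus come from 1 and 4.

## Roads not taken

Alternative 1: The cut is the C7–C8 bonds of both core-bound side units at once. The bis-imide A2 (both phenols of diphenol 15 alkylated) would be enolised twice and added to two molecules of O-benzylvanillin A3 to give the bis-adduct A1.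
- Merits: four stereocentres in one operation, and it exploits the fact that G1 and G2 have the same configuration. In the side-chain phase it would be about five steps shorter than the sequential plan; in step economy it is the better road there.
- Weak points: it says nothing about the origin of enantiopure 15. After the double aldol the two ends are again identical, both guaiacyl phenols being benzylated, while the target needs a third unit on one end only. The ends must then be differentiated statistically on an advanced, polar intermediate that cannot be recycled as easily as 15.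
- Comparison: the chosen plan uses the same aldol reaction three times and shares its risk. Against the shorter sequence it sets an early, recyclable desymmetrisation (step 10) and an enantioselective entry to the core.

Alternative 2: The cut is C7–C8 and C9'–C8' of one tetrahydrofuran ring. A carbonyl ylide freed by CsF from the α-silyl chloromethyl ether A6 would add across the alkene of the (R)-butenolide A5 to give the bicyclic lactone A4.
- Merits: the two aryl groups arrive separately and already carry different protecting groups (benzyl and allyl). The ends are differentiated by construction, which is better than the statistical step of the chosen plan.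
- Weak points: the ylide is not stabilised and its aryl group has no strong bias between exo and endo, so C7 is uncertain. A5 has an acidic, benzylic γ-hydrogen and can racemise through its dienolate under the fluoride conditions. A4 still has C9 as a carbonyl, so reduction to the lactol and deoxygenation are needed next to a benzylic lactone C–O bond that ionises easily. A5 needs its own asymmetric synthesis.
- Comparison: the chosen plan gives up the built-in differentiation but fixes C8 and C8' by a sigmatropic transfer with a predictable sense, and it reaches the correct oxidation level at C9 directly.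

Alternative 3: The cut is the two aryl–C7 bonds. The bis-lactol diacetate A8 would be ionised by BF3·OEt2 and two equivalents of the arylzinc bromide A9 would add from the convex face to give the dibenzyl ether A7.
- Merits: the C–C bond formation is irreversible and the convex-face attack sets the exo aryl groups under kinetic control. This is arguably a safer way to fix C7 and C7' than the reversible C–O closure of step 8.
- Weak points: it needs the same enantiopure bis-lactol 9 and so does not replace the key step of the chosen plan; it only replaces steps 7 and 8. Lewis-acid coupling of arylzinc halides with furanosyl cations is less secure than a Grignard addition. A7 has two benzyl groups, so a hydrogenolysis and the same desymmetrisation would follow.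
- Comparison: the chosen plan keeps this road as the fallback for step 8.

Key step: step 4

Remark: the diphenol with the 7R,8S,7'R,8'S configuration is called (−)-syringaresinol here by relation to the pinoresinol series; oxazolidinones 17 and 32, vanillin acetate 27 and the simple reagents are taken as commercial.

Notation: lignan numbering is used. "Syr" is the (−)-syringaresinol core with phenol oxygens O-4 and O-4'. Xc(R) and Xc(S) are (4R)- and (4S)-4-benzyl-2-oxooxazolidin-3-yl. Units G1 (on O-4'), G2 (on O-4) and G3 (on the phenol oxygen of G2) are ArC7H(OH)–C8H(C9H2OH)– groups bonded through C8. Full names are in the compound list.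

## Route

Step 1
Reactants: 1 (R)-but-3-yn-2-ol (2 equiv; two molecules are joined)
Product: 2 (2R,7R)-octa-3,5-diyne-2,7-diol
Conditions: CuCl (10 mol%), TMEDA, O2 (1 atm), acetone, rt
Reagents that add atoms: (R)-but-3-yn-2-ol (second molecule of 1), C[C@@H](O)C#C
Why: Glaser–Hay oxidative homocoupling joins two molecules of the terminal alkyne at their sp carbons with O2 as the oxidant; the free propargylic hydroxyl is tolerated and the carbinol centres take no part, so the (R,R)-diol should form without loss of configuration.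

Step 2
Reactants: 2 (2R,7R)-octa-3,5-diyne-2,7-diol
Product: 3 (2R,3Z,5Z,7R)-octa-3,5-diene-2,7-diol
Conditions: Zn dust activated with Cu(OAc)2 and AgNO3, MeOH–H2O (1:1), 40 °C
Reagents that add atoms: none
Why: Semi-reduction of a conjugated diyne by activated zinc adds two hydrogens cis to each triple bond and does not reduce the resulting alkenes, so the (Z,Z)-diene should result; the propargylic hydroxyls speed the reduction and the stereocentres are untouched.

Step 3
Reactants: 3 (2R,3Z,5Z,7R)-octa-3,5-diene-2,7-diol; 4 tributyl(iodomethyl)stannane (2 equiv react, one per hydroxyl)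
Product: 5 (2R,3Z,5Z,7R)-2,7-bis[(tributylstannyl)methoxy]octa-3,5-diene
Conditions: KH (2.5 equiv), THF, 0 °C; then 4 (2.4 equiv), rt
Reagents that add atoms: tributyl(iodomethyl)stannane (second molecule of 4), CCCC[Sn](CCCC)(CCCC)CI
Why: Two-fold Williamson ether synthesis of the dipotassium alkoxide with two molecules of a primary α-stannyl iodide; no bond to the carbinol carbons is broken, so the R configuration and the Z geometry are kept.

Step 4
Reactants: 5 (2R,3Z,5Z,7R)-2,7-bis[(tributylstannyl)methoxy]octa-3,5-diene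
Product: 8 (2S,3S)-2,3-bis[(E)-prop-1-en-1-yl]butane-1,4-diol, via bis(lithiomethyl) ether 6 (not isolated), via monorearranged lithium alkoxide 7 (not isolated)
Conditions: n-BuLi (3 equiv), THF, −78 °C → −40 °C; then H2O
Reagents that add atoms: none
Why: Tin–lithium exchange at both Bu3Sn–CH2 groups gives the bis(α-alkoxymethyllithium) 6, and each carbanion attacks the far carbon of its own (Z)-alkene on the face from which the C–O bond leaves, a suprafacial [2,3]-sigmatropic shift through a five-membered envelope transition state; the closest known reaction is the Wittig–Still rearrangement of secondary (Z)-allylic stannylmethyl ethers. The first shift turns the diene into 7, in which the second ether is still allylic to an unconjugated (Z)-alkene, so the second shift is an ordinary case of the same reaction and the C8–C9 and C8'–C9' bonds form in turn. No ring closes. C8 is set by the (R)-carbinol at C2 of 5 and C8' by the (R)-carbinol at C7: with a (Z)-alkene, allylic 1,3-strain between the carbinol methyl group and the cis vinylic substituent leaves only the conformer with the carbinol hydrogen in the alkene plane, which fixes the face that carries oxygen and hence the migrating CH2 group. The same conformer places the methyl group trans across the new double bond, so both propenyl groups should be E. The two ends of 5 are homotopic, so both transfers have the same sense and the C2-symmetric (S,S)-diol is expected, not the meso isomer. The step needs [2,3]- over [1,2]-shift and no proton transfer to the carbanions; the low temperature, the non-stabilised carbanion and the fast intramolecular shift secure this.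

Step 5
Reactants: 8 (2S,3S)-2,3-bis[(E)-prop-1-en-1-yl]butane-1,4-diol
Product: 9 (3aS,6aS)-tetrahydro-1H,3H-furo[3,4-c]furan-1,4-diol (anomer mixture)
Conditions: O3, CH2Cl2–MeOH (4:1), −78 °C; then Me2S, −78 °C → rt
Reagents that add atoms: ozone, [O-][O+]=O
Why: Ozonolysis with reductive work-up cleaves both propenyl groups to aldehydes (C7, C7'); each is captured at once by the CH2OH group on the neighbouring stereocentre as a five-membered lactol, and the cis-fused bicycle that results holds C8 and C8' against epimerisation.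

Step 6
Reactants: 10 4-bromo-2,6-dimethoxyphenol
Product: 11 (4-bromo-2,6-dimethoxyphenoxy)(tert-butyl)dimethylsilane
Conditions: t-BuMe2SiCl, imidazole, DMF, rt
Reagents that add atoms: tert-butyldimethylsilyl chloride, CC(C)(C)[Si](C)(C)Cl
Why: Imidazole-assisted silylation of the phenol; the aryl silyl ether survives magnesium insertion and the Grignard reagent and can later be removed by fluoride without acid.

Step 7
Reactants: 9 (3aS,6aS)-tetrahydro-1H,3H-furo[3,4-c]furan-1,4-diol; 11 (4-bromo-2,6-dimethoxyphenoxy)(tert-butyl)dimethylsilane (two aryl groups are transferred; used in excess)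
Product: 13 (2S,3S)-2,3-bis({4-[(tert-butyldimethylsilyl)oxy]-3,5-dimethoxyphenyl}(hydroxy)methyl)butane-1,4-diol (carbinol epimers), via arylmagnesium bromide 12 (not isolated)
Conditions: 11 (6 equiv), Mg, THF, reflux; then 9, THF, 0 → 40 °C; aq NH4Cl
Reagents that add atoms: (4-bromo-2,6-dimethoxyphenoxy)(tert-butyl)dimethylsilane (second molecule of 11), COc1cc(Br)cc(OC)c1O[Si](C)(C)C(C)(C)C
Why: Grignard addition to a lactol: two equivalents of 12 deprotonate the hemiacetal hydroxyls, the magnesium lactolates open to alkoxy aldehydes and each aldehyde takes up one aryl group from a further equivalent. The carbinol configuration does not matter because both carbinol carbons are ionised in step 8, and C8 and C8' stay intact as long as addition outruns enolisation.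

Step 8
Reactants: 13 (2S,3S)-2,3-bis({4-[(tert-butyldimethylsilyl)oxy]-3,5-dimethoxyphenyl}(hydroxy)methyl)butane-1,4-diol
Product: 14 4,4'-di-O-(tert-butyldimethylsilyl)-Syr
Conditions: TsOH·H2O (0.2 equiv), CH2Cl2, 4 Å molecular sieves, 0 °C → rt, short reaction time
Reagents that add atoms: none
Why: Acid-catalysed dehydrative etherification (SN1): each benzylic carbinol ionises to a cation stabilised by the ring oxygens and is trapped by the CH2OH group of the other arm in a five-membered ring closure, giving the cis-fused bicycle. The aryl group takes the exo position, trans to the substituent on the adjacent ring-fusion carbon, so C8 and C8' set C7 and C7' as R and both carbinol epimers converge on one product.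

Step 9
Reactants: 14 4,4'-di-O-(tert-butyldimethylsilyl)-Syr
Product: 15 (−)-syringaresinol
Conditions: Bu4NF (2.2 equiv), AcOH (2.2 equiv), THF, 0 °C
Reagents that add atoms: none
Why: Fluoride cleavage of aryl silyl ethers; the acetic acid buffer keeps the phenols protonated, so neither base-promoted oxidation nor acid-promoted epimerisation of the benzylic ring ethers should occur.

Step 10
Reactants: 15 (−)-syringaresinol
Product: 16 4-O-benzyl-Syr
Conditions: BnBr (1.0 equiv, slow addition), K2CO3 (1.1 equiv), DMF, rt; unreacted 15 is recovered and used again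
Reagents that add atoms: benzyl bromide, BrCc1ccccc1
Why: Williamson ether synthesis; the two phenols are related by the C2 axis, so only one mono-ether exists, and one equivalent of halide gives a statistical mixture from which 16 is separated.

Step 11
Reactants: 17 (R)-4-benzyl-oxazolidin-2-one
Product: 18 (R)-4-benzyl-3-(bromoacetyl)oxazolidin-2-one
Conditions: n-BuLi (1.0 equiv), THF, −78 °C; then BrCH2COBr, −78 °C
Reagents that add atoms: bromoacetyl bromide, BrCC(Br)=O
Why: N-acylation of the lithiated oxazolidinone by an acid bromide; at low temperature attack at the acyl carbon is much faster than displacement of the α-bromide.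

Step 12
Reactants: 16 4-O-benzyl-Syr; 18 (R)-4-benzyl-3-(bromoacetyl)oxazolidin-2-one
Product: 19 4-O-benzyl-4'-O-[2-oxo-2-Xc(R)-ethyl]-Syr
Conditions: K2CO3 (1.5 equiv), KI (0.1 equiv), acetone, rt → 40 °C
Reagents that add atoms: none
Why: Williamson ether synthesis at a primary α-halo carbonyl carbon, a very fast SN2 electrophile; carbonate is too weak to enolise or cleave the imide, and 16 has only one free phenol.

Step 13
Reactants: 20 vanillin
Product: 21 3-methoxy-4-[(triisopropylsilyl)oxy]benzaldehyde
Conditions: i-Pr3SiCl, imidazole, DMF, rt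
Reagents that add atoms: triisopropylsilyl chloride, CC(C)[Si](Cl)(C(C)C)C(C)C
Why: Silylation of the phenol; the bulky aryl silyl ether should survive carbonate, LiBH4 and hydrogenolysis and leaves by fluoride at the end.

Step 14
Reactants: 19 4-O-benzyl-4'-O-[2-oxo-2-Xc(R)-ethyl]-Syr; 21 3-methoxy-4-[(triisopropylsilyl)oxy]benzaldehyde
Product: 23 4-O-benzyl-Syr with the (2S,3S)-anti aldol imide of unit G1 on O-4' (aryl OSi(i-Pr)3), via O-trimethylsilyl aldolate 22 (not isolated)
Conditions: MgCl2 (0.2 equiv), Et3N (2.5 equiv), Me3SiCl (2 equiv), 21 (1.5 equiv), EtOAc, rt; then PPTS (cat.), MeOH, 0 °C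
Reagents that add atoms: none
Why: Magnesium-halide-catalysed direct anti-aldol of an N-acyloxazolidinone with a non-enolisable aromatic aldehyde (soft enolisation; silylation of the aldolate turns the catalyst over). The chelated (Z)-enolate is attacked on the face opposite the benzyl group of the (R)-auxiliary through a boat-like transition state, which sets C8 and C7 of G1 anti (erythro) in the 7S,8R sense.

Step 15
Reactants: 23 4-O-benzyl-Syr with the (2S,3S)-anti aldol imide of unit G1 on O-4'
Product: 24 4-O-benzyl-Syr with the (7S,8R)-G1 diol on O-4' (aryl OSi(i-Pr)3)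
Conditions: LiBH4 (3 equiv), MeOH (2 equiv), THF, 0 °C
Reagents that add atoms: none
Why: Reductive cleavage of the N-acyloxazolidinone by hydride attack at the exocyclic carbonyl gives the C9 alcohol and frees the auxiliary; no bond to C7 or C8 is broken, and benzyl and silyl ethers are inert.

Step 16
Reactants: 24 4-O-benzyl-Syr with the (7S,8R)-G1 diol on O-4'
Product: 25 Syr with free O-4 phenol and the (7S,8R)-G1 diol on O-4' (aryl OSi(i-Pr)3)
Conditions: H2 (1 atm), 10% Pd/C, EtOAc, rt; stopped when 24 is consumed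
Reagents that add atoms: none
Why: Hydrogenolysis of an aryl benzyl ether under neutral conditions in an aprotic solvent; benzylic alcohols, benzylic ring ethers and the aryl silyl ether react much more slowly.

Step 17
Reactants: 25 Syr with free O-4 phenol and the (7S,8R)-G1 diol on O-4'; 18 (R)-4-benzyl-3-(bromoacetyl)oxazolidin-2-one
Product: 26 4-O-[2-oxo-2-Xc(R)-ethyl]-Syr with the (7S,8R)-G1 diol on O-4'
Conditions: K2CO3 (1.5 equiv), KI (0.1 equiv), acetone, rt
Reagents that add atoms: none
Why: Williamson ether synthesis as in step 12; of the hydroxyl groups present only the phenol is deprotonated by K2CO3, so the aliphatic diol needs no protection.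

Step 18
Reactants: 26 4-O-[2-oxo-2-Xc(R)-ethyl]-Syr with the (7S,8R)-G1 diol on O-4'; 27 4-formyl-2-methoxyphenyl acetate
Product: 30 Syr with the (2S,3S)-anti aldol imide of unit G2 on O-4 (aryl OAc) beside the G1 diol on O-4', via bis(trimethylsilyl) imide 28 (not isolated), via tris(trimethylsilyl) adduct 29 (not isolated)
Conditions: Me3SiCl (5 equiv), Et3N (6 equiv), EtOAc, rt; then MgCl2 (0.3 equiv), 27 (1.5 equiv), rt; then PPTS (cat.), MeOH, 0 °C
Reagents that add atoms: none
Why: The same magnesium-halide-catalysed anti-aldol as in step 14; the two free hydroxyls are first capped as Me3Si ethers by reagents the aldol needs anyway, and all Me3Si ethers fall off in the mildly acidic methanol. The (R)-auxiliary again gives the 7S,8R sense (unit G2), and the acetate both masks the phenol and makes the aldehyde more electrophilic.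

Step 19
Reactants: 30 Syr with the (2S,3S)-anti aldol imide of unit G2 on O-4 beside the G1 diol on O-4'
Product: 31 Syr with the (7S,8R)-G2 diol on O-4 (free guaiacyl phenol) beside the G1 diol on O-4'
Conditions: LiBH4 (5 equiv), MeOH, THF, 0 °C → rt
Reagents that add atoms: none
Why: LiBH4 reduces the imide to the C9 alcohol and cleaves the aryl acetate in the same operation, so the G2 phenol needed for the next ether bond appears without a separate deprotection.

Step 20
Reactants: 32 (S)-4-benzyl-oxazolidin-2-one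
Product: 33 (S)-4-benzyl-3-(bromoacetyl)oxazolidin-2-one
Conditions: n-BuLi (1.0 equiv), THF, −78 °C; then BrCH2COBr, −78 °C
Reagents that add atoms: bromoacetyl bromide, BrCC(Br)=O
Why: N-acylation of the lithiated oxazolidinone, as in step 11.

Step 21
Reactants: 31 Syr with the (7S,8R)-G2 diol on O-4 beside the G1 diol on O-4'; 33 (S)-4-benzyl-3-(bromoacetyl)oxazolidin-2-one
Product: 34 31 with 2-oxo-2-Xc(S)-ethyl on the G2 phenol oxygen
Conditions: K2CO3 (1.5 equiv), KI (0.1 equiv), acetone, rt
Reagents that add atoms: none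
Why: Williamson ether synthesis; the guaiacyl hydroxyl of G2 is the only free phenol (the G1 phenol is silylated, both core oxygens are alkylated), and the four aliphatic hydroxyls are not deprotonated by carbonate.

Step 22
Reactants: 34 31 with 2-oxo-2-Xc(S)-ethyl on the G2 phenol oxygen; 27 4-formyl-2-methoxyphenyl acetate
Product: 37 31 with the (2R,3R)-anti aldol imide of unit G3 on the G2 phenol oxygen (aryl OAc), via tetrakis(trimethylsilyl) imide 35 (not isolated), via pentakis(trimethylsilyl) adduct 36 (not isolated)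
Conditions: Me3SiCl (8 equiv), Et3N (9 equiv), EtOAc, rt; then MgCl2 (0.3 equiv), 27 (1.5 equiv), rt; then PPTS (cat.), MeOH, 0 °C
Reagents that add atoms: none
Why: The same anti-aldol with transient silylation of the four hydroxyls; the (S)-auxiliary shields the other enolate face, so C7 and C8 of G3 are set in the mirror-image 7R,8S sense by the reagent alone, the existing stereocentres being too remote to interfere.

Step 23
Reactants: 37 31 with the (2R,3R)-anti aldol imide of unit G3 on the G2 phenol oxygen
Product: 38 the target as its mono(triisopropylsilyl) ether at the G1 phenol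
Conditions: LiBH4 (5 equiv), MeOH, THF, 0 °C → rt
Reagents that add atoms: none
Why: Reductive removal of the auxiliary and cleavage of the aryl acetate by LiBH4, as in step 19.

Step 24
Reactants: 38 the target as its mono(triisopropylsilyl) ether at the G1 phenol
Product: 39 CNP0316493.2
Conditions: Bu4NF (1.2 equiv), AcOH (1.2 equiv), THF, 0 °C
Reagents that add atoms: none
Why: Fluoride cleavage of the aryl silyl ether under buffered, near-neutral conditions, which should leave the benzylic alcohols, the ring ethers and the free phenols unchanged.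

## Compound list

1 | (R)-but-3-yn-2-ol | C[C@@H](O)C#C | starting material
2 | (2R,7R)-octa-3,5-diyne-2,7-diol | C[C@@H](O)C#CC#C[C@@H](C)O | intermediate
3 | (2R,3Z,5Z,7R)-octa-3,5-diene-2,7-diol | C[C@@H](O)/C=C\C=C/[C@@H](C)O | intermediate
4 | tributyl(iodomethyl)stannane | CCCC[Sn](CCCC)(CCCC)CI | starting material
5 | (2R,3Z,5Z,7R)-2,7-bis[(tributylstannyl)methoxy]octa-3,5-diene | C[C@@H](OC[Sn](CCCC)(CCCC)CCCC)/C=C\C=C/[C@@H](C)OC[Sn](CCCC)(CCCC)CCCC | intermediate
6 | (2R,3Z,5Z,7R)-2,7-bis(lithiomethoxy)octa-3,5-diene | C[C@@H](OC[Li])/C=C\C=C/[C@@H](C)OC[Li] | intermediate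
7 | lithium (2S,3Z,5R)-5-(lithiomethoxy)-2-[(E)-prop-1-en-1-yl]hex-3-en-1-olate | C/C=C/[C@H](CO[Li])/C=C\[C@@H](C)OC[Li] | intermediate
8 | (2S,3S)-2,3-bis[(E)-prop-1-en-1-yl]butane-1,4-diol | C/C=C/[C@H](CO)[C@@H](CO)/C=C/C | intermediate
9 | (3aS,6aS)-tetrahydro-1H,3H-furo[3,4-c]furan-1,4-diol (anomer mixture) | OC1OC[C@@H]2[C@H]1COC2O | intermediate
10 | 4-bromo-2,6-dimethoxyphenol | COc1cc(Br)cc(OC)c1O | starting material
11 | (4-bromo-2,6-dimethoxyphenoxy)(tert-butyl)dimethylsilane | COc1cc(Br)cc(OC)c1O[Si](C)(C)C(C)(C)C | intermediate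
12 | {4-[(tert-butyldimethylsilyl)oxy]-3,5-dimethoxyphenyl}magnesium bromide | COc1cc([Mg]Br)cc(OC)c1O[Si](C)(C)C(C)(C)C | intermediate
13 | (2S,3S)-2,3-bis({4-[(tert-butyldimethylsilyl)oxy]-3,5-dimethoxyphenyl}(hydroxy)methyl)butane-1,4-diol (epimers at the two carbinol carbons) | OC(c1cc(OC)c(O[Si](C)(C)C(C)(C)C)c(OC)c1)[C@H](CO)[C@@H](CO)C(O)c1cc(OC)c(O[Si](C)(C)C(C)(C)C)c(OC)c1 | intermediate
14 | (1R,3aS,4R,6aS)-1,4-bis{4-[(tert-butyldimethylsilyl)oxy]-3,5-dimethoxyphenyl}tetrahydro-1H,3H-furo[3,4-c]furan | COc1cc([C@@H]2OC[C@@H]3[C@H]2CO[C@H]3c2cc(OC)c(O[Si](C)(C)C(C)(C)C)c(OC)c2)cc(OC)c1O[Si](C)(C)C(C)(C)C | intermediate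
15 | (−)-syringaresinol, 4,4'-[(1R,3aS,4R,6aS)-tetrahydro-1H,3H-furo[3,4-c]furan-1,4-diyl]bis(2,6-dimethoxyphenol) | COc1cc([C@@H]2OC[C@@H]3[C@H]2CO[C@H]3c2cc(OC)c(O)c(OC)c2)cc(OC)c1O | intermediate
16 | 4-O-benzyl-(−)-syringaresinol | COc1cc([C@@H]2OC[C@@H]3[C@H]2CO[C@H]3c2cc(OC)c(O)c(OC)c2)cc(OC)c1OCc1ccccc1 | intermediate
17 | (R)-4-benzyl-oxazolidin-2-one | O=C1N[C@H](Cc2ccccc2)CO1 | starting material
18 | (R)-4-benzyl-3-(bromoacetyl)oxazolidin-2-one | BrCC(=O)N1[C@H](Cc2ccccc2)COC1=O | intermediate
19 | 4-O-benzyl-4'-O-{2-[(4R)-4-benzyl-2-oxooxazolidin-3-yl]-2-oxoethyl}-(−)-syringaresinol | COc1cc([C@@H]2OC[C@@H]3[C@H]2CO[C@H]3c2cc(OC)c(OCC(=O)N3[C@H](Cc4ccccc4)COC3=O)c(OC)c2)cc(OC)c1OCc1ccccc1 | intermediate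
20 | vanillin (4-hydroxy-3-methoxybenzaldehyde) | COc1cc(C=O)ccc1O | starting material
21 | 3-methoxy-4-[(triisopropylsilyl)oxy]benzaldehyde | COc1cc(C=O)ccc1O[Si](C(C)C)(C(C)C)C(C)C | intermediate
22 | 4-O-benzyl-4'-O-{(1S,2S)-1-[(4R)-4-benzyl-2-oxooxazolidine-3-carbonyl]-2-[3-methoxy-4-(triisopropylsilyloxy)phenyl]-2-(trimethylsilyloxy)ethyl}-(−)-syringaresinol | COc1cc([C@@H]2OC[C@@H]3[C@H]2CO[C@H]3c2cc(OC)c(O[C@H](C(=O)N3[C@H](Cc4ccccc4)COC3=O)[C@@H](O[Si](C)(C)C)c3ccc(O[Si](C(C)C)(C(C)C)C(C)C)c(OC)c3)c(OC)c2)cc(OC)c1OCc1ccccc1 | intermediate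
23 | 4-O-benzyl-4'-O-{(1S,2S)-1-[(4R)-4-benzyl-2-oxooxazolidine-3-carbonyl]-2-hydroxy-2-[3-methoxy-4-(triisopropylsilyloxy)phenyl]ethyl}-(−)-syringaresinol | COc1cc([C@@H]2OC[C@@H]3[C@H]2CO[C@H]3c2cc(OC)c(O[C@H](C(=O)N3[C@H](Cc4ccccc4)COC3=O)[C@@H](O)c3ccc(O[Si](C(C)C)(C(C)C)C(C)C)c(OC)c3)c(OC)c2)cc(OC)c1OCc1ccccc1 | intermediate
24 | 4-O-benzyl-4'-O-{(1S,2R)-1,3-dihydroxy-1-[3-methoxy-4-(triisopropylsilyloxy)phenyl]propan-2-yl}-(−)-syringaresinol | COc1cc([C@@H]2OC[C@@H]3[C@H]2CO[C@H]3c2cc(OC)c(O[C@H](CO)[C@@H](O)c3ccc(O[Si](C(C)C)(C(C)C)C(C)C)c(OC)c3)c(OC)c2)cc(OC)c1OCc1ccccc1 | intermediate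
25 | 4'-O-{(1S,2R)-1,3-dihydroxy-1-[3-methoxy-4-(triisopropylsilyloxy)phenyl]propan-2-yl}-(−)-syringaresinol | COc1cc([C@@H]2OC[C@@H]3[C@H]2CO[C@H]3c2cc(OC)c(O[C@H](CO)[C@@H](O)c3ccc(O[Si](C(C)C)(C(C)C)C(C)C)c(OC)c3)c(OC)c2)cc(OC)c1O | intermediate
26 | 4-O-{2-[(4R)-4-benzyl-2-oxooxazolidin-3-yl]-2-oxoethyl}-4'-O-{(1S,2R)-1,3-dihydroxy-1-[3-methoxy-4-(triisopropylsilyloxy)phenyl]propan-2-yl}-(−)-syringaresinol | COc1cc([C@@H]2OC[C@@H]3[C@H]2CO[C@H]3c2cc(OC)c(O[C@H](CO)[C@@H](O)c3ccc(O[Si](C(C)C)(C(C)C)C(C)C)c(OC)c3)c(OC)c2)cc(OC)c1OCC(=O)N1[C@H](Cc2ccccc2)COC1=O | intermediate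
27 | 4-formyl-2-methoxyphenyl acetate (vanillin acetate) | COc1cc(C=O)ccc1OC(C)=O | starting material
28 | bis(trimethylsilyl) ether of 26 (C7–O and C9–O of unit G1) | COc1cc([C@@H]2OC[C@@H]3[C@H]2CO[C@H]3c2cc(OC)c(O[C@H](CO[Si](C)(C)C)[C@@H](O[Si](C)(C)C)c3ccc(O[Si](C(C)C)(C(C)C)C(C)C)c(OC)c3)c(OC)c2)cc(OC)c1OCC(=O)N1[C@H](Cc2ccccc2)COC1=O | intermediate
29 | tris(trimethylsilyl) ether of 30 (C7–O and C9–O of G1, C7–O of G2) | COc1cc([C@@H]2OC[C@@H]3[C@H]2CO[C@H]3c2cc(OC)c(O[C@H](CO[Si](C)(C)C)[C@@H](O[Si](C)(C)C)c3ccc(O[Si](C(C)C)(C(C)C)C(C)C)c(OC)c3)c(OC)c2)cc(OC)c1O[C@H](C(=O)N1[C@H](Cc2ccccc2)COC1=O)[C@@H](O[Si](C)(C)C)c1ccc(OC(C)=O)c(OC)c1 | intermediate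
30 | 4-O-{(1S,2S)-2-(4-acetoxy-3-methoxyphenyl)-1-[(4R)-4-benzyl-2-oxooxazolidine-3-carbonyl]-2-hydroxyethyl}-4'-O-{(1S,2R)-1,3-dihydroxy-1-[3-methoxy-4-(triisopropylsilyloxy)phenyl]propan-2-yl}-(−)-syringaresinol | COc1cc([C@@H]2OC[C@@H]3[C@H]2CO[C@H]3c2cc(OC)c(O[C@H](CO)[C@@H](O)c3ccc(O[Si](C(C)C)(C(C)C)C(C)C)c(OC)c3)c(OC)c2)cc(OC)c1O[C@H](C(=O)N1[C@H](Cc2ccccc2)COC1=O)[C@@H](O)c1ccc(OC(C)=O)c(OC)c1 | intermediate
31 | 4-O-[(1S,2R)-1,3-dihydroxy-1-(4-hydroxy-3-methoxyphenyl)propan-2-yl]-4'-O-{(1S,2R)-1,3-dihydroxy-1-[3-methoxy-4-(triisopropylsilyloxy)phenyl]propan-2-yl}-(−)-syringaresinol | COc1cc([C@@H]2OC[C@@H]3[C@H]2CO[C@H]3c2cc(OC)c(O[C@H](CO)[C@@H](O)c3ccc(O[Si](C(C)C)(C(C)C)C(C)C)c(OC)c3)c(OC)c2)cc(OC)c1O[C@H](CO)[C@@H](O)c1ccc(O)c(OC)c1 | intermediate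
32 | (S)-4-benzyl-oxazolidin-2-one | O=C1N[C@@H](Cc2ccccc2)CO1 | starting material
33 | (S)-4-benzyl-3-(bromoacetyl)oxazolidin-2-one | BrCC(=O)N1[C@@H](Cc2ccccc2)COC1=O | intermediate
34 | 4-O-{(1S,2R)-1-[4-({2-[(4S)-4-benzyl-2-oxooxazolidin-3-yl]-2-oxoethyl}oxy)-3-methoxyphenyl]-1,3-dihydroxypropan-2-yl}-4'-O-{(1S,2R)-1,3-dihydroxy-1-[3-methoxy-4-(triisopropylsilyloxy)phenyl]propan-2-yl}-(−)-syringaresinol | COc1cc([C@@H]2OC[C@@H]3[C@H]2CO[C@H]3c2cc(OC)c(O[C@H](CO)[C@@H](O)c3ccc(O[Si](C(C)C)(C(C)C)C(C)C)c(OC)c3)c(OC)c2)cc(OC)c1O[C@H](CO)[C@@H](O)c1ccc(OCC(=O)N2[C@@H](Cc3ccccc3)COC2=O)c(OC)c1 | intermediate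
35 | tetrakis(trimethylsilyl) ether of 34 (C7–O and C9–O of G1 and of G2) | COc1cc([C@@H]2OC[C@@H]3[C@H]2CO[C@H]3c2cc(OC)c(O[C@H](CO[Si](C)(C)C)[C@@H](O[Si](C)(C)C)c3ccc(O[Si](C(C)C)(C(C)C)C(C)C)c(OC)c3)c(OC)c2)cc(OC)c1O[C@H](CO[Si](C)(C)C)[C@@H](O[Si](C)(C)C)c1ccc(OCC(=O)N2[C@@H](Cc3ccccc3)COC2=O)c(OC)c1 | intermediate
36 | pentakis(trimethylsilyl) ether of 37 (C7–O and C9–O of G1 and of G2, C7–O of G3) | COc1cc([C@@H]2OC[C@@H]3[C@H]2CO[C@H]3c2cc(OC)c(O[C@H](CO[Si](C)(C)C)[C@@H](O[Si](C)(C)C)c3ccc(O[Si](C(C)C)(C(C)C)C(C)C)c(OC)c3)c(OC)c2)cc(OC)c1O[C@H](CO[Si](C)(C)C)[C@@H](O[Si](C)(C)C)c1ccc(O[C@@H](C(=O)N2[C@@H](Cc3ccccc3)COC2=O)[C@H](O[Si](C)(C)C)c2ccc(OC(C)=O)c(OC)c2)c(OC)c1 | intermediate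
37 | 4-O-{(1S,2R)-1-[4-({(1R,2R)-2-(4-acetoxy-3-methoxyphenyl)-1-[(4S)-4-benzyl-2-oxooxazolidine-3-carbonyl]-2-hydroxyethyl}oxy)-3-methoxyphenyl]-1,3-dihydroxypropan-2-yl}-4'-O-{(1S,2R)-1,3-dihydroxy-1-[3-methoxy-4-(triisopropylsilyloxy)phenyl]propan-2-yl}-(−)-syringaresinol | COc1cc([C@@H]2OC[C@@H]3[C@H]2CO[C@H]3c2cc(OC)c(O[C@H](CO)[C@@H](O)c3ccc(O[Si](C(C)C)(C(C)C)C(C)C)c(OC)c3)c(OC)c2)cc(OC)c1O[C@H](CO)[C@@H](O)c1ccc(O[C@@H](C(=O)N2[C@@H](Cc3ccccc3)COC2=O)[C@H](O)c2ccc(OC(C)=O)c(OC)c2)c(OC)c1 | intermediate
38 | 4-O-{(1S,2R)-1-[4-({(1R,2S)-1,3-dihydroxy-1-(4-hydroxy-3-methoxyphenyl)propan-2-yl}oxy)-3-methoxyphenyl]-1,3-dihydroxypropan-2-yl}-4'-O-{(1S,2R)-1,3-dihydroxy-1-[3-methoxy-4-(triisopropylsilyloxy)phenyl]propan-2-yl}-(−)-syringaresinol | COc1cc([C@@H]2OC[C@@H]3[C@H]2CO[C@H]3c2cc(OC)c(O[C@H](CO)[C@@H](O)c3ccc(O[Si](C(C)C)(C(C)C)C(C)C)c(OC)c3)c(OC)c2)cc(OC)c1O[C@H](CO)[C@@H](O)c1ccc(O[C@@H](CO)[C@H](O)c2ccc(O)c(OC)c2)c(OC)c1 | intermediate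
39 | CNP0316493.2: 4-O-{(1S,2R)-1-[4-({(1R,2S)-1,3-dihydroxy-1-(4-hydroxy-3-methoxyphenyl)propan-2-yl}oxy)-3-methoxyphenyl]-1,3-dihydroxypropan-2-yl}-4'-O-[(1S,2R)-1,3-dihydroxy-1-(4-hydroxy-3-methoxyphenyl)propan-2-yl]-(−)-syringaresinol | COc1cc([C@@H](O)[C@H](CO)Oc2ccc([C@H](O)[C@@H](CO)Oc3c(OC)cc([C@@H]4OC[C@@H]5[C@H]4CO[C@H]5c4cc(OC)c(O[C@H](CO)[C@@H](O)c5ccc(O)c(OC)c5)c(OC)c4)cc3OC)cc2OC)ccc1O | target

## Step count and weak points

Total: 24 steps. Longest linear sequence: 20 steps from 1 (steps 1–5, 7–10, 12, 14–19, 21–24). Steps 6, 11, 13 and 20 prepare building blocks.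

**Step 4 (key step).** The second shift is the weaker one. The carbanion of 7 must attack an alkene carbon next to the new tertiary centre, and it sits in a molecule that already carries a lithium alkoxide and a doubly allylic C–H. The likely failures are a competing [1,2]-shift and quenching of the second carbanion by proton transfer before it rearranges.

The fallback sets out from 3 and comes back at 8; it exchanges the α-alkoxymethyllithium for an ester enolate, which cannot take the [1,2] path. Diol 3 would be alkylated twice with tert-butyl bromoacetate under phase-transfer conditions to give di-tert-butyl 2,2'-{[(2R,3Z,5Z,7R)-octa-3,5-diene-2,7-diyl]bis(oxy)}diacetate F1. A double enolate [2,3]-Wittig rearrangement (LDA, THF, −78 → 0 °C) should then give, with the same suprafacial 1,3-transfer, di-tert-butyl (3S,4S)-2,5-dihydroxy-3,4-bis[(E)-prop-1-en-1-yl]hexanedioate F2. LiAlH4 would reduce it to (3S,4S)-3,4-bis[(E)-prop-1-en-1-yl]hexane-1,2,5,6-tetraol F3. NaIO4 would cleave both 1,2-diols to (2S,3S)-2,3-bis[(E)-prop-1-en-1-yl]butanedial F4, which is reduced in the same flask with NaBH4 to 8.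

**Step 8.** The ring closure is reversible under the acid that causes it, and the preference for the exo,exo isomer over its C7 epimer is kinetic, not strongly thermodynamic. Prolonged exposure would erode the exo selectivity by re-ionisation of the benzylic ring ethers.

The fallback sets out from 9 (with 12 made as in step 7) and comes back at 14; it forms the aryl–C7 bonds irreversibly on the closed bicycle. Bis-lactol 9 would be acetylated (Ac2O, pyridine) to (3aS,6aS)-tetrahydro-1H,3H-furo[3,4-c]furan-1,4-diyl diacetate F5. Grignard reagent 12 would be transmetalated with ZnBr2 to {4-[(tert-butyldimethylsilyl)oxy]-3,5-dimethoxyphenyl}zinc bromide F6. BF3·OEt2 (CH2Cl2, −40 °C) would ionise each anomeric acetate, and F6 would add to the oxocarbenium ion from the convex face to give 14.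

**Step 12 (and likewise steps 17 and 21).** The phenoxide may attack the exocyclic imide carbonyl of 18 instead of the CH2Br carbon. This acyl transfer would release the oxazolidinone and consume the phenol as an aryl bromoacetate.

The fallback sets out from 16 and comes back at 19; it builds the imide after the ether. Phenol 16 would be alkylated with bromoacetic acid (NaH, 2.2 equiv, THF) to give 4-O-benzyl-4'-O-(carboxymethyl)-(−)-syringaresinol F7. Pivaloyl chloride and Et3N would convert it into the mixed anhydride of F7 with pivalic acid F8. F8 would acylate the lithium salt of 17 (n-BuLi, THF, −78 °C) to give 19.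

**Step 14 (and likewise steps 18 and 22).** The magnesium-catalysed aldol is less secure for an aryloxyacetyl imide and an electron-rich aldehyde than for the simple cases. Two processes could spoil it: a slow addition that allows retro-aldol equilibration, and poor anti selectivity if the aryloxy oxygen competes for magnesium and loosens the chelated transition state.

The fallback sets out from 16 and comes back at 24; it uses the boron syn-aldol and corrects C7 afterwards. Phenol 16 would be alkylated with the (S)-reagent 33 to give 4-O-benzyl-4'-O-{2-[(4S)-4-benzyl-2-oxooxazolidin-3-yl]-2-oxoethyl}-(−)-syringaresinol F9. Its dibutylboron enolate (Bu2BOTf, i-Pr2NEt, CH2Cl2, −78 °C) should add to 21 in the syn sense through a chair transition state to give the (2S,3R)-syn adduct F10, in which C8 already has the target configuration. A Mitsunobu reaction with 4-nitrobenzoic acid (PPh3, DIAD) would invert C7 to give the (2S,3S)-4-nitrobenzoate F11. LiBH4 would remove the auxiliary and the ester together to give 24. For steps 18 and 22 the same sequence applies with the auxiliaries exchanged.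

## Further compounds

F1 | step 4 | di-tert-butyl 2,2'-{[(2R,3Z,5Z,7R)-octa-3,5-diene-2,7-diyl]bis(oxy)}diacetate | C[C@@H](OCC(=O)OC(C)(C)C)/C=C\C=C/[C@@H](C)OCC(=O)OC(C)(C)C
F2 | step 4 | di-tert-butyl (3S,4S)-2,5-dihydroxy-3,4-bis[(E)-prop-1-en-1-yl]hexanedioate (carbinol epimers) | C/C=C/[C@H](C(O)C(=O)OC(C)(C)C)[C@@H](C(O)C(=O)OC(C)(C)C)/C=C/C
F3 | step 4 | (3S,4S)-3,4-bis[(E)-prop-1-en-1-yl]hexane-1,2,5,6-tetraol (carbinol epimers) | C/C=C/[C@H](C(O)CO)[C@@H](C(O)CO)/C=C/C
F4 | step 4 | (2S,3S)-2,3-bis[(E)-prop-1-en-1-yl]butanedial | C/C=C/[C@H](C=O)[C@@H](C=O)/C=C/C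
F5 | step 8 | (3aS,6aS)-tetrahydro-1H,3H-furo[3,4-c]furan-1,4-diyl diacetate (anomer mixture) | CC(=O)OC1OC[C@@H]2[C@H]1COC2OC(C)=O
F6 | step 8 | {4-[(tert-butyldimethylsilyl)oxy]-3,5-dimethoxyphenyl}zinc bromide | COc1cc([Zn]Br)cc(OC)c1O[Si](C)(C)C(C)(C)C
F7 | step 12 | 4-O-benzyl-4'-O-(carboxymethyl)-(−)-syringaresinol | COc1cc([C@@H]2OC[C@@H]3[C@H]2CO[C@H]3c2cc(OC)c(OCC(O)=O)c(OC)c2)cc(OC)c1OCc1ccccc1
F8 | step 12 | mixed anhydride of F7 with pivalic acid | COc1cc([C@@H]2OC[C@@H]3[C@H]2CO[C@H]3c2cc(OC)c(OCC(=O)OC(=O)C(C)(C)C)c(OC)c2)cc(OC)c1OCc1ccccc1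
F9 | step 14 | 4-O-benzyl-4'-O-{2-[(4S)-4-benzyl-2-oxooxazolidin-3-yl]-2-oxoethyl}-(−)-syringaresinol | COc1cc([C@@H]2OC[C@@H]3[C@H]2CO[C@H]3c2cc(OC)c(OCC(=O)N3[C@@H](Cc4ccccc4)COC3=O)c(OC)c2)cc(OC)c1OCc1ccccc1
F10 | step 14 | 4-O-benzyl-4'-O-{(1S,2R)-1-[(4S)-4-benzyl-2-oxooxazolidine-3-carbonyl]-2-hydroxy-2-[3-methoxy-4-(triisopropylsilyloxy)phenyl]ethyl}-(−)-syringaresinol | COc1cc([C@@H]2OC[C@@H]3[C@H]2CO[C@H]3c2cc(OC)c(O[C@H](C(=O)N3[C@@H](Cc4ccccc4)COC3=O)[C@H](O)c3ccc(O[Si](C(C)C)(C(C)C)C(C)C)c(OC)c3)c(OC)c2)cc(OC)c1OCc1ccccc1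
F11 | step 14 | 4-O-benzyl-4'-O-{(1S,2S)-1-[(4S)-4-benzyl-2-oxooxazolidine-3-carbonyl]-2-[3-methoxy-4-(triisopropylsilyloxy)phenyl]-2-[(4-nitrobenzoyl)oxy]ethyl}-(−)-syringaresinol | COc1cc([C@@H]2OC[C@@H]3[C@H]2CO[C@H]3c2cc(OC)c(O[C@H](C(=O)N3[C@@H](Cc4ccccc4)COC3=O)[C@@H](OC(=O)c3ccc(cc3)[N+](=O)[O-])c3ccc(O[Si](C(C)C)(C(C)C)C(C)C)c(OC)c3)c(OC)c2)cc(OC)c1OCc1ccccc1
A1 | alternative 1 | (−)-syringaresinol 4,4'-bis-O-{(1S,2S)-1-[(4R)-4-benzyl-2-oxooxazolidine-3-carbonyl]-2-[4-(benzyloxy)-3-methoxyphenyl]-2-hydroxyethyl} ether | COc1cc(ccc1OCc1ccccc1)[C@H](O)[C@@H](C(=O)N1[C@H](Cc2ccccc2)COC1=O)Oc1c(OC)cc(cc1OC)[C@@H]1OC[C@@H]2[C@H]1CO[C@H]2c1cc(OC)c(O[C@H](C(=O)N2[C@H](Cc3ccccc3)COC2=O)[C@@H](O)c2ccc(OCc3ccccc3)c(OC)c2)c(OC)c1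
A2 | alternative 1 | (−)-syringaresinol 4,4'-bis-O-{2-[(4R)-4-benzyl-2-oxooxazolidin-3-yl]-2-oxoethyl} ether | COc1cc([C@@H]2OC[C@@H]3[C@H]2CO[C@H]3c2cc(OC)c(OCC(=O)N3[C@H](Cc4ccccc4)COC3=O)c(OC)c2)cc(OC)c1OCC(=O)N1[C@H](Cc2ccccc2)COC1=O
A3 | alternative 1 | 4-(benzyloxy)-3-methoxybenzaldehyde | COc1cc(C=O)ccc1OCc1ccccc1
A4 | alternative 2 | exo,exo-2-[4-(benzyloxy)-3,5-dimethoxyphenyl]-6-[4-(allyloxy)-3,5-dimethoxyphenyl]-3,7-dioxabicyclo[3.3.0]octan-8-one | COc1cc([C@@H]2OC[C@@H]3[C@H]2C(=O)O[C@H]3c2cc(OC)c(OCC=C)c(OC)c2)cc(OC)c1OCc1ccccc1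
A5 | alternative 2 | (R)-5-[4-(allyloxy)-3,5-dimethoxyphenyl]furan-2(5H)-one | O=C1O[C@H](C=C1)c1cc(OC)c(OCC=C)c(OC)c1
A6 | alternative 2 | {[4-(benzyloxy)-3,5-dimethoxyphenyl](chloromethoxy)methyl}trimethylsilane (racemic) | COc1cc(C(OCCl)[Si](C)(C)C)cc(OC)c1OCc1ccccc1
A7 | alternative 3 | O,O'-dibenzyl-(−)-syringaresinol | COc1cc([C@@H]2OC[C@@H]3[C@H]2CO[C@H]3c2cc(OC)c(OCc3ccccc3)c(OC)c2)cc(OC)c1OCc1ccccc1
A8 | alternative 3 | (3aS,6aS)-tetrahydro-1H,3H-furo[3,4-c]furan-1,4-diyl diacetate (anomer mixture) | CC(=O)OC1OC[C@@H]2[C@H]1COC2OC(C)=O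
A9 | alternative 3 | [4-(benzyloxy)-3,5-dimethoxyphenyl]zinc bromide | COc1cc([Zn]Br)cc(OC)c1OCc1ccccc1
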